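Saturday's flask holds more coupling partner than Tuesday's, 0.168 M against 0.0375 M, since the equivalents follow the substrate.

| flask | substrate | coupling partner | temperature | remark | time |
|---|---|---|---|---|---|
| blue | 0.0089 M | 2.5 equiv | 55 °C | run made earlier |  |
| grey | 0.045 M | 2.5 equiv | 70 °C | run made earlier |  |
| Tuesday's | 0.015 M | 2.50 equiv | 70 °C |  | 8.0 d |
| Saturday's | 0.067 M | 2.50 equiv | 70 °C |  | 8.0 d |

- which of the two ends with the higher amount of target, in percent of the substrate charged ("neither" if they lie within 2 percentage points) (Tuesday's / Saturday's / neither)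
- target at the end, in percent of the substrate charged, Tuesday's
- target at the end, in percent of the substrate charged, Saturday's

- steps that have been proposed: substrate + coupling partner <-> intermediate; intermediate -> side product; intermediate <-> target + by-product; target <-> isomer of the product
- where the amount of substrate changes, what is given in equivalents or mol% on it follows

| run | time / d | target / % | substrate / % |
|---|---|---|---|
| blue | 0.625 | 1.0 | 98.4 |
| blue | 1.04 | 0.3 | 98.0 |
| blue | 1.67 | 0 | 98.0 |
| blue | 4.00 | 0.9 | 96.4 |
| blue | 5.00 | 0.3 | 96.2 |
| blue | 8.00 | 1.1 | 93.9 |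
| grey | 0.333 | 1.8 | 92.0 |
| grey | 0.500 | 0.5 | 89.7 |
| grey | 0.833 | 3.3 | 86.8 |
| grey | 1.67 | 3.5 | 81.2 |
| grey | 2.50 | 5.3 | 75.8 |
| grey | 4.00 | 7.7 | 67.2 |

(readings scatter by 0.5 percentage points)

The blue run is colder, and its target readings never pass 1.1%, so I read the grey run, which stands at the temperature of both new flasks. After a quick first drop to 86.8% at 0.833 d, grey substrate falls steadily to 67.2% at 4.00 d. That is a pseudo-first-order constant of 0.0808 d⁻¹, read from two readings.

But the proposed first step takes the coupling partner, so I scale this constant with c(coupling partner) and multiply by the time. Saturday's gets 0.963, and this is what I carry: the drain number. Tuesday's gets 0.216.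

The crossing lies at one. In my rule, target grows in step with the number below it and bends towards a ceiling above it. Target is the ceiling times one minus e to the minus number, and the last grey target reading puts that ceiling at 27.9%. So I expect 5.40% for Tuesday's and 17.2% for Saturday's, which ends higher.

The forecast names Saturday's, with 6% for Tuesday's and 15% for Saturday's; its ground: “The rate scales with partner concentration”.

The flasks give Saturday's as the higher, with 6.03% for Tuesday's and 16.5% for Saturday's.

    substrate + coupling partner ⇌ intermediate (K = 0.660 M⁻¹, k = 11.0 M⁻¹ h⁻¹, Ea = 60.0 kJ mol⁻¹, ΔH = −28.0 kJ mol⁻¹)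
    intermediate → side product (k = 0.0340 h⁻¹, Ea = 125 kJ mol⁻¹)
    intermediate ⇌ target + by-product (K = 2.80 M, k = 0.0210 h⁻¹, Ea = 126 kJ mol⁻¹, ΔH = −8.00 kJ mol⁻¹)
    target ⇌ isomer of the product (K = 0.370, k = 0.0420 h⁻¹, Ea = 116 kJ mol⁻¹, ΔH = 7.00 kJ mol⁻¹)
    (constants at 70 °C)

Saturday's has not come to rest at 8.0 d: 37.9% substrate still stands there. The neighbour of Saturday's charged with 6.20 equiv of coupling partner has a drain number of 2.39, so my rule gives 25.3% target, and that flask ends with 24.2% target. At ten times the time, Saturday's number is 9.63, and the rule gives 27.9% target, above the 24.3% target that stands in Saturday's then. At 80.0 d, Tuesday's reaches 23.4% target with 14.5% substrate, and Saturday's holds 1.22% substrate.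

The data stem from a simulated flask on assumed constants; scatter was added.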